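Ring B is cut across two C–C bonds into methyl coumalate and the ethynyl ether of the ring C phenol. The key step exploits the 1,4-substitution of ring B: C4 bears the diaryl ether oxygen and C1 the benzylic CH2 of the bridge to ring A. A 5-carbomethoxy-2-pyrone and an oxygen-substituted alkyne deliver exactly this pattern after [4+2] addition and CO2 extrusion. In one operation ring B should form with the C–O link to ring C in place and an ester at C1 that later becomes the bridge carbon. The precursor is a terminal aryloxyacetylene whose aryl group is the O-methylated C/D bibenzyl, reached from the phenol through a dichlorovinyl ether.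

Key step: step 6

Remark: compounds 1, 3, 13 and 18 are taken as purchasable; both Wittig steps should give E/Z mixtures that are carried on unseparated because the next step saturates the double bond, so 5 and 20 are drawn without alkene geometry.

Step 1
Reactants: 1 2,5-dimethoxybenzyl alcohol
Product: 2 (2,5-dimethoxybenzyl)triphenylphosphonium bromide
Conditions: PPh3·HBr (1.05 equiv), MeCN, reflux
Reagents that add atoms: triphenylphosphine hydrobromide, [Br-].[PH+](c1ccccc1)(c1ccccc1)c1ccccc1
Why: The electron-rich benzylic alcohol should ionise under the acidic conditions and be captured by triphenylphosphine (phosphonium salt formation by nucleophilic substitution), which gives the Wittig salt without a separate halide step.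

Step 2
Reactants: 2 (2,5-dimethoxybenzyl)triphenylphosphonium bromide; 3 3-(benzyloxy)-4-methoxybenzaldehyde (O-benzylisovanillin)
Product: 5 2-(benzyloxy)-4-[2-(2,5-dimethoxyphenyl)ethenyl]-1-methoxybenzene (E/Z mixture), via phosphonium ylide 4 (not isolated)
Conditions: KOtBu (1.1 equiv), THF, 0 °C; then 3, 0 °C to rt
Reagents that add atoms: none
Why: Wittig olefination of a non-enolisable aromatic aldehyde by a semi-stabilised benzylic ylide is dependable, the alkene geometry is irrelevant, and the benzyl ether masks the phenol oxygen that later becomes the diaryl ether oxygen.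

Step 3
Reactants: 5 2-(benzyloxy)-4-[2-(2,5-dimethoxyphenyl)ethenyl]-1-methoxybenzene (E/Z mixture)
Product: 6 5-[2-(2,5-dimethoxyphenyl)ethyl]-2-methoxyphenol
Conditions: H2 (1 atm), 10% Pd/C, EtOAc–EtOH, rt
Reagents that add atoms: none
Why: Catalytic hydrogenation over palladium should saturate the stilbene and hydrogenolyse the benzyl ether in the same flask while the three methyl ethers remain untouched.

Step 4
Reactants: 6 5-[2-(2,5-dimethoxyphenyl)ethyl]-2-methoxyphenol; 7 trichloroethylene
Product: 9 2-{[(E)-1,2-dichloroethenyl]oxy}-4-[2-(2,5-dimethoxyphenyl)ethyl]-1-methoxybenzene, via dichloroacetylene 8 (not isolated)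
Conditions: 7 (2 equiv), K2CO3 (2 equiv), DMF, 70 °C, N2
Reagents that add atoms: none
Why: Base eliminates HCl from trichloroethylene to give transient dichloroacetylene, and the phenoxide adds to it in anti fashion (nucleophilic addition to a haloalkyne followed by protonation), which sets the E geometry of the 1,2-dichlorovinyl ether.

Step 5
Reactants: 9 2-{[(E)-1,2-dichloroethenyl]oxy}-4-[2-(2,5-dimethoxyphenyl)ethyl]-1-methoxybenzene
Product: 12 2-(ethynyloxy)-4-[2-(2,5-dimethoxyphenyl)ethyl]-1-methoxybenzene, via chloroethynyl aryl ether 10 (not isolated), via lithium aryloxyacetylide 11 (not isolated)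
Conditions: n-BuLi (2.2 equiv), THF, −78 to −40 °C; then MeOH, −78 °C; cold aqueous NaHCO3 work-up, solvent exchanged to toluene below 0 °C and the solution used at once
Reagents that add atoms: none
Why: Vinylic deprotonation and loss of LiCl should give the chloroalkyne, chlorine–lithium exchange with the second equivalent should give the acetylide, and protonation should release the terminal ynol ether (dehydrohalogenation and halogen–metal exchange route to ynol ethers).

Step 6
Reactants: 12 2-(ethynyloxy)-4-[2-(2,5-dimethoxyphenyl)ethyl]-1-methoxybenzene; 13 methyl coumalate (methyl 2-oxo-2H-pyran-5-carboxylate)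
Product: 15 methyl 4-{5-[2-(2,5-dimethoxyphenyl)ethyl]-2-methoxyphenoxy}benzoate, via bridged bicyclic lactone 14 (not isolated)
Conditions: 13 (2 equiv), dry toluene, 100–110 °C, sealed tube, Ar
Reagents that add atoms: none
Why: Proposed new method: the ynol ether, whose HOMO is raised by the oxygen lone pair, should add across C3 and C6 of the electron-poor pyrone in an asynchronous inverse-electron-demand [4+2] cycloaddition, with its terminal CH carbon bonding to C6 (activated by both the C5 ester and the vinylogous lactone carbonyl) and its oxygen-bearing carbon bonding to C3. The closest known reaction type is the thermal cycloaddition of methyl coumalate to enol ethers, ketene acetals and ynamines, which gives para-substituted benzoates after loss of CO2; an aryloxyacetylene as partner is the untested element. Ring B is closed by this intermolecular [4+2] addition, which forms two C–C bonds, and the bridged lactone 14 should then lose CO2 in a retro-[4+2] step that aromatises the ring without any separate elimination or oxidation. No stereocenter has to be controlled, since the two bridgehead centres of 14 vanish on aromatisation. The step needs regioselectivity (ester para to the aryloxy group), and the matched polarisation of the partners secures it: the largest acceptor coefficient lies at C6 of the coumalate and the largest donor coefficient at the unsubstituted alkyne carbon. Excess pyrone, dilution and exclusion of acid and water should favour cycloaddition over self-reaction of the ynol ether, whose aryl group offers no hydrogen for a ketene-forming retro-ene fragmentation.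

Step 7
Reactants: 15 methyl 4-{5-[2-(2,5-dimethoxyphenyl)ethyl]-2-methoxyphenoxy}benzoate
Product: 16 (4-{5-[2-(2,5-dimethoxyphenyl)ethyl]-2-methoxyphenoxy}phenyl)methanol
Conditions: LiAlH4, THF, 0 °C; aqueous NaOH work-up
Reagents that add atoms: none
Why: Hydride reduction of an aryl ester to the benzylic alcohol (LiAlH4 reduction) is clean in the presence of aryl methyl ethers and the diaryl ether.

Step 8
Reactants: 16 (4-{5-[2-(2,5-dimethoxyphenyl)ethyl]-2-methoxyphenoxy}phenyl)methanol
Product: 17 4-{5-[2-(2,5-dimethoxyphenyl)ethyl]-2-methoxyphenoxy}benzaldehyde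
Conditions: activated MnO2 (10 equiv), CH2Cl2, rt
Reagents that add atoms: none
Why: Activated MnO2 oxidises benzylic alcohols selectively to aldehydes without over-oxidation and should leave the electron-rich rings and the bibenzyl CH2 groups alone.

Step 9
Reactants: 17 4-{5-[2-(2,5-dimethoxyphenyl)ethyl]-2-methoxyphenoxy}benzaldehyde; 18 (3-methoxybenzyl)triphenylphosphonium chloride
Product: 20 4-[2-(2,5-dimethoxyphenyl)ethyl]-1-methoxy-2-{4-[2-(3-methoxyphenyl)ethenyl]phenoxy}benzene (E/Z mixture), via phosphonium ylide 19 (not isolated)
Conditions: KOtBu (1.2 equiv), THF, 0 °C; then 17, 0 °C to rt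
Reagents that add atoms: none
Why: Wittig olefination of the aromatic aldehyde by the semi-stabilised 3-methoxybenzyl ylide should attach ring A and its bridge carbon, and the geometry of the new alkene does not matter.

Step 10
Reactants: 20 4-[2-(2,5-dimethoxyphenyl)ethyl]-1-methoxy-2-{4-[2-(3-methoxyphenyl)ethenyl]phenoxy}benzene (E/Z mixture)
Product: 21 4-[2-(2,5-dimethoxyphenyl)ethyl]-1-methoxy-2-{4-[2-(3-methoxyphenyl)ethyl]phenoxy}benzene
Conditions: H2 (1 atm), 10% Pd/C, EtOAc, rt
Reagents that add atoms: none
Why: Catalytic hydrogenation should saturate both stilbene isomers to the bibenzyl, and no hydrogenolysable group is present.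

Step 11
Reactants: 21 4-[2-(2,5-dimethoxyphenyl)ethyl]-1-methoxy-2-{4-[2-(3-methoxyphenyl)ethyl]phenoxy}benzene
Product: 22 2-[2-(4-hydroxy-3-{4-[2-(3-hydroxyphenyl)ethyl]phenoxy}phenyl)ethyl]benzene-1,4-diol (target)
Conditions: BBr3 (8 equiv), CH2Cl2, −78 °C to rt, Ar; then ice-water, extraction under Ar with an aqueous Na2S2O4 wash
Reagents that add atoms: none
Why: BBr3 should cleave all four aryl methyl ethers by Lewis acid complexation and bromide attack at methyl (Lewis acid ether cleavage), the diaryl ether has no alkyl carbon to attack, and aqueous work-up hydrolyses the mixed aryl borates, with air excluded because the hydroquinone ring D is oxidisable.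

Compound list
1 | 2,5-dimethoxybenzyl alcohol | COc1ccc(OC)c(CO)c1 | starting material
2 | (2,5-dimethoxybenzyl)triphenylphosphonium bromide | COc1ccc(OC)c(C[P+](c2ccccc2)(c2ccccc2)c2ccccc2)c1.[Br-] | intermediate
3 | 3-(benzyloxy)-4-methoxybenzaldehyde (O-benzylisovanillin) | COc1ccc(C=O)cc1OCc1ccccc1 | starting material
4 | (2,5-dimethoxybenzylidene)triphenylphosphorane | COc1ccc(OC)c(C=P(c2ccccc2)(c2ccccc2)c2ccccc2)c1 | intermediate (not isolated)
5 | 2-(benzyloxy)-4-[2-(2,5-dimethoxyphenyl)ethenyl]-1-methoxybenzene, E/Z mixture | COc1ccc(C=Cc2cc(OC)ccc2OC)cc1OCc1ccccc1 | intermediate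
6 | 5-[2-(2,5-dimethoxyphenyl)ethyl]-2-methoxyphenol | COc1ccc(CCc2cc(OC)ccc2OC)cc1O | intermediate
7 | trichloroethylene | ClC=C(Cl)Cl | starting material
8 | dichloroacetylene | ClC#CCl | intermediate (not isolated)
9 | 2-{[(E)-1,2-dichloroethenyl]oxy}-4-[2-(2,5-dimethoxyphenyl)ethyl]-1-methoxybenzene | COc1ccc(CCc2cc(OC)ccc2OC)cc1O/C(Cl)=C\Cl | intermediate
10 | 2-[(chloroethynyl)oxy]-4-[2-(2,5-dimethoxyphenyl)ethyl]-1-methoxybenzene | ClC#COc1cc(CCc2cc(OC)ccc2OC)ccc1OC | intermediate (not isolated)
11 | lithium {5-[2-(2,5-dimethoxyphenyl)ethyl]-2-methoxyphenoxy}acetylide | [Li]C#COc1cc(CCc2cc(OC)ccc2OC)ccc1OC | intermediate (not isolated)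
12 | 2-(ethynyloxy)-4-[2-(2,5-dimethoxyphenyl)ethyl]-1-methoxybenzene | C#COc1cc(CCc2cc(OC)ccc2OC)ccc1OC | intermediate
13 | methyl coumalate (methyl 2-oxo-2H-pyran-5-carboxylate) | COC(=O)C1=COC(=O)C=C1 | starting material
14 | methyl 8-{5-[2-(2,5-dimethoxyphenyl)ethyl]-2-methoxyphenoxy}-3-oxo-2-oxabicyclo[2.2.2]octa-5,7-diene-6-carboxylate, racemic | O=C1OC2C=C(Oc3cc(CCc4cc(OC)ccc4OC)ccc3OC)C1C=C2C(=O)OC | intermediate (not isolated)
15 | methyl 4-{5-[2-(2,5-dimethoxyphenyl)ethyl]-2-methoxyphenoxy}benzoate | COC(=O)c1ccc(Oc2cc(CCc3cc(OC)ccc3OC)ccc2OC)cc1 | intermediate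
16 | (4-{5-[2-(2,5-dimethoxyphenyl)ethyl]-2-methoxyphenoxy}phenyl)methanol | OCc1ccc(Oc2cc(CCc3cc(OC)ccc3OC)ccc2OC)cc1 | intermediate
17 | 4-{5-[2-(2,5-dimethoxyphenyl)ethyl]-2-methoxyphenoxy}benzaldehyde | O=Cc1ccc(Oc2cc(CCc3cc(OC)ccc3OC)ccc2OC)cc1 | intermediate
18 | (3-methoxybenzyl)triphenylphosphonium chloride | COc1cccc(C[P+](c2ccccc2)(c2ccccc2)c2ccccc2)c1.[Cl-] | starting material
19 | (3-methoxybenzylidene)triphenylphosphorane | COc1cccc(C=P(c2ccccc2)(c2ccccc2)c2ccccc2)c1 | intermediate (not isolated)
20 | 4-[2-(2,5-dimethoxyphenyl)ethyl]-1-methoxy-2-{4-[2-(3-methoxyphenyl)ethenyl]phenoxy}benzene, E/Z mixture | COc1cccc(C=Cc2ccc(Oc3cc(CCc4cc(OC)ccc4OC)ccc3OC)cc2)c1 | intermediate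
21 | 4-[2-(2,5-dimethoxyphenyl)ethyl]-1-methoxy-2-{4-[2-(3-methoxyphenyl)ethyl]phenoxy}benzene | COc1cccc(CCc2ccc(Oc3cc(CCc4cc(OC)ccc4OC)ccc3OC)cc2)c1 | intermediate
22 | 2-[2-(4-hydroxy-3-{4-[2-(3-hydroxyphenyl)ethyl]phenoxy}phenyl)ethyl]benzene-1,4-diol | Oc1cccc(CCc2ccc(Oc3cc(CCc4cc(O)ccc4O)ccc3O)cc2)c1 | target

Total step count: 11. Longest linear sequence: 11 steps (from 1 to 22; compounds 3, 7, 13 and 18 enter as purchased partners).

Steps most likely to fail

Step 6 carries the main risk. The ynol ether may oligomerise or be hydrated faster than the pyrone intercepts it, or the addition may lose its regiocontrol. The fallback is nucleophilic aromatic substitution, an established way to diaryl ethers: phenol 6 and 4-fluorobenzaldehyde with K2CO3 in DMF at 130 °C should give aldehyde 17 directly. It sets out from 6 and comes back to the route at 17, leaving out steps 4 to 8, and makes no compound outside the list (entry F0).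

Step 5 is next. The terminal ynol ether may be lost through hydration to the aryl acetate or through oligomerisation during quench, work-up and solvent exchange, and ring lithiation next to a methoxy group may compete if the temperature drifts. The fallback sets out from 9: the same n-BuLi treatment gives acetylide 11, which is capped with Me3SiCl at −78 °C to give the silyl-protected ynol ether 2-{[(trimethylsilyl)ethynyl]oxy}-4-[2-(2,5-dimethoxyphenyl)ethyl]-1-methoxybenzene F1. This should tolerate chromatography and cold storage. Bu4NF in THF at 0 °C immediately before the cycloaddition should release the terminal alkyne, so the fallback comes back to the route at 12.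

Step 4 is third. Transient dichloroacetylene may escape or polymerise before the phenoxide captures it, leaving the O-vinylation incomplete. The fallback sets out from 6 and builds the two alkyne carbons by formate olefination instead. Acetic formic anhydride and pyridine in CH2Cl2 at 0 °C should give the aryl formate 5-[2-(2,5-dimethoxyphenyl)ethyl]-2-methoxyphenyl formate F2. Corey–Fuchs-type dibromo-olefination (CBr4, PPh3, CH2Cl2, 0 °C) should then give the dibromovinyl ether 2-[(2,2-dibromoethenyl)oxy]-4-[2-(2,5-dimethoxyphenyl)ethyl]-1-methoxybenzene F3. n-BuLi (2.1 equiv, THF, −78 °C) should convert F3 into acetylide 11 by bromine–lithium exchange, loss of LiBr with hydrogen shift, and deprotonation. The fallback comes back to the route at 11, which is quenched with methanol as in step 5.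

Further compounds
F0 | step 6 | none | none
F1 | step 5 | 2-{[(trimethylsilyl)ethynyl]oxy}-4-[2-(2,5-dimethoxyphenyl)ethyl]-1-methoxybenzene | C[Si](C)(C)C#COc1cc(CCc2cc(OC)ccc2OC)ccc1OC
F2 | step 4 | 5-[2-(2,5-dimethoxyphenyl)ethyl]-2-methoxyphenyl formate | O=COc1cc(CCc2cc(OC)ccc2OC)ccc1OC
F3 | step 4 | 2-[(2,2-dibromoethenyl)oxy]-4-[2-(2,5-dimethoxyphenyl)ethyl]-1-methoxybenzene | BrC(Br)=COc1cc(CCc2cc(OC)ccc2OC)ccc1OC
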